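**Plan**

- Retrosynthesis: ring C is opened at O1–C2 (oxa-Michael), the chalcone is cut at C2=C3 (aldol) and at C4–C4a (aryl ketone), and ring A is cut at C7–C8, C4a–C8a and C6–C7 into a 4-prenyl-3-tert-butoxycyclobutenone and a lavandulyl siloxyalkyne.
- Enabling feature: ring A (C4a, C5, C6, C7, C8, C8a) carries oxygens at C5, C7 and C8a that alternate with carbon substituents at C6 (prenyl), C8 (lavandulyl) and C4a, the resorcinol pattern a vinylketene and an ynol ether deliver.
- Forward order: siloxyalkyne (steps 1–6) and cyclobutenone (steps 7–8) are fused to ring A (step 9); then C4a bromination, acetylation, Claisen–Schmidt condensation with the ring B aldehyde, closure of ring C and deprotection.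
- Stereochemistry: the lavandulyl centre comes from an Evans deconjugative alkylation on (S)-4-benzyloxazolidinone; C2 (S) comes from a catalyst-controlled oxa-Michael closure.
- Oxygen differentiation: O5 is a tert-butyl ether (from the ynol ether), O8a a TIPS ether (from the siloxyalkyne, later O1), O7, O2′ and O4′ are MOM ethers; all fall with acid at the end.

Key step: step 9

Assumption: the quinidine-derived thiourea is taken to give the 2S series in step 15; the quinine-derived pseudo-enantiomer closes the ring with the opposite sense and replaces it if a trial closure shows the reverse.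
Assumption: 5-methylhex-4-enoic acid (22) is taken as a purchasable acid.
Names used: prenyl = 3-methylbut-2-en-1-yl; lavandulyl = (2R)-5-methyl-2-(prop-1-en-2-yl)hex-4-en-1-yl (same spatial arrangement as in (S)-lavandulol; only the descriptor changes); MOM = methoxymethyl; TIPS = triisopropylsilyl; ring A positions are given in flavanone numbering.

**Route**

Step 1
Reactants: 1 (4S)-4-benzyl-1,3-oxazolidin-2-one; 2 3-methylbut-2-enoyl chloride
Product: 4 (4S)-4-benzyl-3-(3-methylbut-2-enoyl)-1,3-oxazolidin-2-one, via N-lithio oxazolidinone 3 (not isolated)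
Conditions: n-BuLi, THF, −78 °C; then 2, −78 to 0 °C
Reagents that add atoms: none
Why: N-acylation of the lithiated oxazolidinone by an acid chloride is the standard entry to N-acyloxazolidinones, and the low temperature and absence of an amine base avoid vinylketene formation from the senecioyl chloride.

Step 2
Reactants: 4 (4S)-4-benzyl-3-(3-methylbut-2-enoyl)-1,3-oxazolidin-2-one; 5 prenyl bromide
Product: 7 (4S)-4-benzyl-3-[(2S)-5-methyl-2-(prop-1-en-2-yl)hex-4-enoyl]-1,3-oxazolidin-2-one, via sodium dienolate 6 (not isolated)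
Conditions: NaN(SiMe3)2, THF, −78 °C; then 5, −78 to −40 °C
Reagents that add atoms: none
Why: Evans-type deconjugative alkylation, in which NaN(SiMe3)2 removes a γ-proton to give the sodium-chelated (Z)-dienolate 6 and the allylic bromide attacks its α-carbon on the face opposite the benzyl group, setting the (S) centre that becomes the lavandulyl stereocentre.

Step 3
Reactants: 7 (4S)-4-benzyl-3-[(2S)-5-methyl-2-(prop-1-en-2-yl)hex-4-enoyl]-1,3-oxazolidin-2-one
Product: 8 (S)-lavandulol
Conditions: LiBH4, Et2O, H2O (1 equiv), 0 °C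
Reagents that add atoms: none
Why: Reductive cleavage of the imide with LiBH4 should give the primary alcohol without epimerising the α-centre or touching the alkenes, and it returns auxiliary 1.

Step 4
Reactants: 8 (S)-lavandulol; 9 ethynyl(trimethyl)silane
Product: 12 trimethyl[(4R)-7-methyl-4-(prop-1-en-2-yl)oct-6-en-1-yn-1-yl]silane, via lavandulyl triflate 10 (not isolated), via lithium trimethylsilylacetylide 11 (not isolated)
Conditions: Tf2O, 2,6-lutidine, CH2Cl2, −78 °C; crude 10 added to 11 (from 9, n-BuLi), THF–DMPU, −78 to −20 °C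
Reagents that add atoms: none
Why: SN2 alkylation of a lithium acetylide by a primary alkyl triflate, which is reactive enough for substitution at low temperature where E2 loss of the allylic β-hydrogen is slow, and the stereocentre sits one carbon away from the reacting centre and is not touched.

Step 5
Reactants: 12 trimethyl[(4R)-7-methyl-4-(prop-1-en-2-yl)oct-6-en-1-yn-1-yl]silane
Product: 13 (4R)-7-methyl-4-(prop-1-en-2-yl)oct-6-en-1-yne
Conditions: K2CO3 (cat.), MeOH, rt
Reagents that add atoms: none
Why: Base-catalysed methanolysis of the alkynyl C–Si bond (protodesilylation) is selective and leaves the rest of the molecule untouched.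

Step 6
Reactants: 13 (4R)-7-methyl-4-(prop-1-en-2-yl)oct-6-en-1-yne
Product: 16 triisopropyl{[(4R)-7-methyl-4-(prop-1-en-2-yl)oct-6-en-1-yn-1-yl]oxy}silane, via lithium acetylide 14 (not isolated), via lithium ynolate 15 (not isolated)
Conditions: n-BuLi, THF, −78 °C; LiOO-t-Bu (from t-BuOOH and LiN(SiMe3)2), −78 to 0 °C; TIPSOTf, −78 °C
Reagents that add atoms: tert-butyl hydroperoxide CC(C)(C)OO; triisopropylsilyl trifluoromethanesulfonate CC(C)[Si](C(C)C)(C(C)C)OS(=O)(=O)C(F)(F)F
Why: Electrophilic oxygenation of the lithium acetylide by lithium tert-butyl peroxide gives lithium ynolate 15, which the hard silyl triflate traps on oxygen to give the bulky, storable TIPS ynol ether (the established acetylide-to-siloxyalkyne sequence).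

Step 7
Reactants: 17 potassium tert-butoxide; 18 trichloroethene
Product: 21 tert-butoxyethyne, via dichlorovinyl ether 19 (not isolated), via lithium tert-butoxyacetylide 20 (not isolated)
Conditions: THF, −50 °C to rt; then n-BuLi (2.2 equiv), −78 to −40 °C; H2O, −78 °C; used as a solution
Reagents that add atoms: none
Why: One-pot ynol ether synthesis from an alkoxide and trichloroethene, in which tert-butoxide adds to dichloroacetylene formed in situ to give 19, n-BuLi effects elimination and chlorine–lithium exchange to 20, and water protonates it.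

Step 8
Reactants: 22 5-methylhex-4-enoic acid; 21 tert-butoxyethyne
Product: 25 3-tert-butoxy-4-(3-methylbut-2-en-1-yl)cyclobut-2-en-1-one (racemic), via acid chloride 23 (not isolated), via prenylketene 24 (not isolated)
Conditions: (COCl)2, DMF (cat.), CH2Cl2, 0 °C to rt, concentrate; then slow addition to 21 (1.5 equiv) and Et3N, Et2O, 0 °C to rt
Reagents that add atoms: none
Why: Dehydrochlorination gives aldoketene 24, which undergoes the regioselective [2+2] cycloaddition of ketenes with alkoxyacetylenes (ketene carbonyl carbon to the terminal alkyne carbon), the classical route to 3-alkoxy-4-alkylcyclobutenones; the ring stereocentre forms racemic and disappears in step 9.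

Step 9
Reactants: 25 3-tert-butoxy-4-(3-methylbut-2-en-1-yl)cyclobut-2-en-1-one; 16 triisopropyl{[(4R)-7-methyl-4-(prop-1-en-2-yl)oct-6-en-1-yn-1-yl]oxy}silane
Product: 30 ring A phenol 5-tert-butoxy-2-lavandulyl-6-prenyl-3-(triisopropylsilyloxy)phenol, via vinylketene 26 (not isolated), via vinylcyclobutenone 27 (not isolated), via dienylketene 28 (not isolated), via cyclohexadienone 29 (not isolated)
Conditions: toluene, 80 °C then 110 °C, sealed tube, argon (25 in slight excess)
Reagents that add atoms: none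
Why: Heating opens 25 by 4π-electrocyclic ring opening to vinylketene 26, whose ketene C=C adds to the siloxyalkyne in a [2+2] cycloaddition (forming C7–C8 and C4a–C8a) to give 27, and a second 4π opening gives dienylketene 28. Ring A then closes by thermal disrotatory 6π-electrocyclisation, the ketene carbon C7 bonding to the prenyl-bearing carbon C6, and dienone 29 tautomerises to phenol 30; this is the Danheiser benzannulation in its siloxyalkyne form, which gives resorcinol monosilyl ethers. No stereocentre is created: the C4 centre of 25 and the transient centres of 27 and 29 vanish on aromatisation, and the lavandulyl centre is two bonds from the alkyne and is not touched. The selectivity needed is the regiochemistry of the [2+2] step, and it is secured by the polarisation of the ynol silyl ether, whose nucleophilic lavandulyl-bearing carbon bonds to the electrophilic ketene carbonyl carbon, so that lavandulyl lands between the C7 hydroxyl and the C8a silyloxy group. Every ring carbon arrives with its final substituent except C4a, and the three oxygens emerge distinguishable (free OH at C7, TIPS ether at C8a, tert-butyl ether at C5), which later makes the C8a oxygen O1.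

Step 10
Reactants: 30 ring A phenol
Product: 31 4-bromo-5-tert-butoxy-2-lavandulyl-6-prenyl-3-(triisopropylsilyloxy)phenol (bromine at C4a)
Conditions: NBS (1.0 equiv), CH2Cl2, −78 °C
Reagents that add atoms: N-bromosuccinimide O=C1CCC(=O)N1Br
Why: Electrophilic aromatic bromination at C4a, the only unsubstituted ring position, para to the free hydroxyl and flanked by two oxygens, which at −78 °C should react faster than the three alkenes, as is known for terpenylated resorcinols.

Step 11
Reactants: 31 C4a bromophenol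
Product: 32 [2-bromo-3-tert-butoxy-5-(methoxymethoxy)-6-lavandulyl-4-prenylphenoxy]triisopropylsilane
Conditions: MOMCl, i-Pr2NEt, CH2Cl2, 0 to 40 °C
Reagents that add atoms: chloromethyl methyl ether COCCl
Why: O-alkylation of the phenol with MOMCl (acetal protection) masks the C7 hydroxyl for the organolithium step and supplies a group that falls with acid at the end.

Step 12
Reactants: 32 aryl bromide; 33 N-methoxy-N-methylacetamide
Product: 35 1-{2-tert-butoxy-4-(methoxymethoxy)-5-lavandulyl-3-prenyl-6-[(triisopropylsilyl)oxy]phenyl}ethan-1-one, via aryllithium 34 (not isolated)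
Conditions: n-BuLi, THF, −78 °C; then 33, −78 to −20 °C; aq NH4Cl
Reagents that add atoms: none
Why: Bromine–lithium exchange followed by Weinreb ketone synthesis, in which the aryllithium adds once to the amide to give a stable chelate that collapses to the methyl ketone on work-up, while the low temperature holds back silyl migration.

Step 13
Reactants: 36 2,4-dihydroxybenzaldehyde
Product: 37 2,4-bis(methoxymethoxy)benzaldehyde
Conditions: MOMCl (2.5 equiv), i-Pr2NEt, CH2Cl2, 0 °C to rt
Reagents that add atoms: chloromethyl methyl ether COCCl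
Why: Double O-alkylation of the phenols with MOMCl gives the base-stable aldehyde needed for the aldol condensation.

Step 14
Reactants: 35 aryl methyl ketone; 37 2,4-bis(methoxymethoxy)benzaldehyde
Product: 39 (2E)-3-[2,4-bis(methoxymethoxy)phenyl]-1-[2-tert-butoxy-6-hydroxy-4-(methoxymethoxy)-5-lavandulyl-3-prenylphenyl]prop-2-en-1-one, via potassium phenoxide 38 (not isolated)
Conditions: KOH, EtOH–H2O, rt; then aq NH4Cl, 0 °C
Reagents that add atoms: none
Why: Claisen–Schmidt aldol condensation, in which hydroxide first cleaves the aryl silyl ether activated by the ortho acyl group to phenoxide 38, its methyl ketone enolate condenses with the non-enolisable aldehyde to the (E)-enone, and the open phenoxide chalcone is the resting form in strong base, so that O8a is freed while O5 stays blocked.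

Step 15
Reactants: 39 2′-hydroxychalcone
Product: 40 (2S)-2-[2,4-bis(methoxymethoxy)phenyl]-5-tert-butoxy-7-(methoxymethoxy)-8-lavandulyl-6-prenyl-2,3-dihydro-4H-chromen-4-one
Conditions: 1-[3,5-bis(trifluoromethyl)phenyl]-3-[(9R)-6′-methoxycinchonan-9-yl]thiourea (10–20 mol %), toluene, 0 °C to rt
Reagents that add atoms: none
Why: Enantioselective intramolecular oxa-Michael addition (6-endo-trig) of a 2′-hydroxychalcone under bifunctional cinchona thiourea catalysis, in which the thiourea binds the enone carbonyl and the quinuclidine activates the phenol so that O8a adds to one face of C2 and the catalyst sets the (2S) configuration, while the 6′-alkoxy group makes the closure thermodynamically favourable and hard to reverse.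

Step 16
Reactants: 40 protected (2S)-flavanone
Product: 41 Kushenol B
Conditions: HCl (3 M aq), MeOH, 40–50 °C, argon
Reagents that add atoms: none
Why: Acid-catalysed methanolysis cleaves the three MOM acetals and the tert-butyl ether (the C5 ether, peri to the carbonyl, being the most labile) under conditions of the kind used to unmask C-prenylated flavanones, and the C2 centre of a flavanone is configurationally stable in acid but not in base.

**Compound list**

1 | (4S)-4-benzyl-1,3-oxazolidin-2-one | O=C1N[C@@H](Cc2ccccc2)CO1 | starting material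
2 | 3-methylbut-2-enoyl chloride | CC(C)=CC(=O)Cl | starting material
3 | N-lithio derivative of 1 | [Li]N1[C@@H](Cc2ccccc2)COC1=O | intermediate
4 | (4S)-4-benzyl-3-(3-methylbut-2-enoyl)-1,3-oxazolidin-2-one | CC(C)=CC(=O)N1[C@@H](Cc2ccccc2)COC1=O | intermediate
5 | 1-bromo-3-methylbut-2-ene (prenyl bromide) | CC(C)=CCBr | starting material
6 | sodium (Z)-dienolate of 4 | C=C(C)/C=C(\O[Na])N1[C@@H](Cc2ccccc2)COC1=O | intermediate
7 | (4S)-4-benzyl-3-[(2S)-5-methyl-2-(prop-1-en-2-yl)hex-4-enoyl]-1,3-oxazolidin-2-one | C=C(C)[C@H](CC=C(C)C)C(=O)N1[C@@H](Cc2ccccc2)COC1=O | intermediate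
8 | (S)-lavandulol, (2S)-5-methyl-2-(prop-1-en-2-yl)hex-4-en-1-ol | C=C(C)[C@H](CC=C(C)C)CO | intermediate
9 | ethynyl(trimethyl)silane | C#C[Si](C)(C)C | starting material
10 | (2S)-5-methyl-2-(prop-1-en-2-yl)hex-4-en-1-yl trifluoromethanesulfonate | C=C(C)[C@H](CC=C(C)C)COS(=O)(=O)C(F)(F)F | intermediate
11 | lithium (trimethylsilyl)acetylide | [Li]C#C[Si](C)(C)C | intermediate
12 | trimethyl[(4R)-7-methyl-4-(prop-1-en-2-yl)oct-6-en-1-yn-1-yl]silane | C=C(C)[C@H](CC=C(C)C)CC#C[Si](C)(C)C | intermediate
13 | (4R)-7-methyl-4-(prop-1-en-2-yl)oct-6-en-1-yne | C=C(C)[C@H](CC=C(C)C)CC#C | intermediate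
14 | lithium acetylide of 13 | C=C(C)[C@H](CC=C(C)C)CC#C[Li] | intermediate
15 | lithium (4R)-7-methyl-4-(prop-1-en-2-yl)oct-6-en-1-yn-1-olate | C=C(C)[C@H](CC=C(C)C)CC#CO[Li] | intermediate
16 | triisopropyl{[(4R)-7-methyl-4-(prop-1-en-2-yl)oct-6-en-1-yn-1-yl]oxy}silane | C=C(C)[C@H](CC=C(C)C)CC#CO[Si](C(C)C)(C(C)C)C(C)C | intermediate
17 | potassium tert-butoxide | CC(C)(C)[O-].[K+] | starting material
18 | trichloroethene | ClC=C(Cl)Cl | starting material
19 | (E)-2-[(1,2-dichloroethenyl)oxy]-2-methylpropane | CC(C)(C)O/C(Cl)=C\Cl | intermediate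
20 | lithium tert-butoxyacetylide | CC(C)(C)OC#C[Li] | intermediate
21 | tert-butoxyethyne | CC(C)(C)OC#C | intermediate
22 | 5-methylhex-4-enoic acid | CC(C)=CCCC(=O)O | starting material
23 | 5-methylhex-4-enoyl chloride | CC(C)=CCCC(=O)Cl | intermediate
24 | 5-methylhexa-1,4-dien-1-one (prenylketene) | CC(C)=CCC=C=O | intermediate
25 | 3-tert-butoxy-4-(3-methylbut-2-en-1-yl)cyclobut-2-en-1-one (racemic) | CC(C)=CCC1C(=O)C=C1OC(C)(C)C | intermediate
26 | (3Z)-3-tert-butoxy-7-methylocta-1,3,6-trien-1-one | O=C=C/C(OC(C)(C)C)=C/CC=C(C)C | intermediate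
27 | 4-[(1Z)-1-tert-butoxy-5-methylhexa-1,4-dien-1-yl]-2-[(2R)-5-methyl-2-(prop-1-en-2-yl)hex-4-en-1-yl]-3-[(triisopropylsilyl)oxy]cyclobut-2-en-1-one (both epimers at the ring carbon) | C=C(C)[C@H](CC=C(C)C)CC1=C(O[Si](C(C)C)(C(C)C)C(C)C)C(C1=O)/C(OC(C)(C)C)=C/CC=C(C)C | intermediate
28 | (3E,5Z)-5-tert-butoxy-9-methyl-2-[(2R)-5-methyl-2-(prop-1-en-2-yl)hex-4-en-1-yl]-3-[(triisopropylsilyl)oxy]deca-1,3,5,8-tetraen-1-one | C=C(C)[C@H](CC=C(C)C)CC(=C=O)/C(O[Si](C(C)C)(C(C)C)C(C)C)=C\C(OC(C)(C)C)=C\CC=C(C)C | intermediate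
29 | 5-tert-butoxy-2-[(2R)-5-methyl-2-(prop-1-en-2-yl)hex-4-en-1-yl]-6-(3-methylbut-2-en-1-yl)-3-[(triisopropylsilyl)oxy]cyclohexa-2,4-dien-1-one (both epimers at C6) | C=C(C)[C@H](CC=C(C)C)CC1=C(O[Si](C(C)C)(C(C)C)C(C)C)C=C(OC(C)(C)C)C(CC=C(C)C)C1=O | intermediate
30 | 5-tert-butoxy-2-[(2R)-5-methyl-2-(prop-1-en-2-yl)hex-4-en-1-yl]-6-(3-methylbut-2-en-1-yl)-3-[(triisopropylsilyl)oxy]phenol | C=C(C)[C@H](CC=C(C)C)Cc1c(O)c(CC=C(C)C)c(OC(C)(C)C)cc1O[Si](C(C)C)(C(C)C)C(C)C | intermediate
31 | 4-bromo-5-tert-butoxy-2-[(2R)-5-methyl-2-(prop-1-en-2-yl)hex-4-en-1-yl]-6-(3-methylbut-2-en-1-yl)-3-[(triisopropylsilyl)oxy]phenol | C=C(C)[C@H](CC=C(C)C)Cc1c(O)c(CC=C(C)C)c(OC(C)(C)C)c(Br)c1O[Si](C(C)C)(C(C)C)C(C)C | intermediate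
32 | {2-bromo-3-tert-butoxy-5-(methoxymethoxy)-6-[(2R)-5-methyl-2-(prop-1-en-2-yl)hex-4-en-1-yl]-4-(3-methylbut-2-en-1-yl)phenoxy}triisopropylsilane | C=C(C)[C@H](CC=C(C)C)Cc1c(OCOC)c(CC=C(C)C)c(OC(C)(C)C)c(Br)c1O[Si](C(C)C)(C(C)C)C(C)C | intermediate
33 | N-methoxy-N-methylacetamide | CON(C)C(C)=O | starting material
34 | {2-tert-butoxy-4-(methoxymethoxy)-5-[(2R)-5-methyl-2-(prop-1-en-2-yl)hex-4-en-1-yl]-3-(3-methylbut-2-en-1-yl)-6-[(triisopropylsilyl)oxy]phenyl}lithium | C=C(C)[C@H](CC=C(C)C)Cc1c(OCOC)c(CC=C(C)C)c(OC(C)(C)C)c([Li])c1O[Si](C(C)C)(C(C)C)C(C)C | intermediate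
35 | 1-{2-tert-butoxy-4-(methoxymethoxy)-5-[(2R)-5-methyl-2-(prop-1-en-2-yl)hex-4-en-1-yl]-3-(3-methylbut-2-en-1-yl)-6-[(triisopropylsilyl)oxy]phenyl}ethan-1-one | C=C(C)[C@H](CC=C(C)C)Cc1c(OCOC)c(CC=C(C)C)c(OC(C)(C)C)c(C(C)=O)c1O[Si](C(C)C)(C(C)C)C(C)C | intermediate
36 | 2,4-dihydroxybenzaldehyde | O=Cc1ccc(O)cc1O | starting material
37 | 2,4-bis(methoxymethoxy)benzaldehyde | COCOc1ccc(C=O)c(OCOC)c1 | intermediate
38 | potassium 2-acetyl-3-tert-butoxy-5-(methoxymethoxy)-6-[(2R)-5-methyl-2-(prop-1-en-2-yl)hex-4-en-1-yl]-4-(3-methylbut-2-en-1-yl)phenolate | C=C(C)[C@H](CC=C(C)C)Cc1c(OCOC)c(CC=C(C)C)c(OC(C)(C)C)c(C(C)=O)c1[O-].[K+] | intermediate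
39 | (2E)-3-[2,4-bis(methoxymethoxy)phenyl]-1-{2-tert-butoxy-6-hydroxy-4-(methoxymethoxy)-5-[(2R)-5-methyl-2-(prop-1-en-2-yl)hex-4-en-1-yl]-3-(3-methylbut-2-en-1-yl)phenyl}prop-2-en-1-one | C=C(C)[C@H](CC=C(C)C)Cc1c(OCOC)c(CC=C(C)C)c(OC(C)(C)C)c(C(=O)/C=C/c2ccc(OCOC)cc2OCOC)c1O | intermediate
40 | (2S)-2-[2,4-bis(methoxymethoxy)phenyl]-5-tert-butoxy-7-(methoxymethoxy)-8-[(2R)-5-methyl-2-(prop-1-en-2-yl)hex-4-en-1-yl]-6-(3-methylbut-2-en-1-yl)-2,3-dihydro-4H-chromen-4-one | C=C(C)[C@H](CC=C(C)C)Cc1c(OCOC)c(CC=C(C)C)c(OC(C)(C)C)c2c1O[C@H](c1ccc(OCOC)cc1OCOC)CC2=O | intermediate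
41 | Kushenol B, (2S)-2-(2,4-dihydroxyphenyl)-5,7-dihydroxy-8-[(2R)-5-methyl-2-(prop-1-en-2-yl)hex-4-en-1-yl]-6-(3-methylbut-2-en-1-yl)-2,3-dihydro-4H-chromen-4-one | C=C(C)[C@H](CC=C(C)C)Cc1c(O)c(CC=C(C)C)c(O)c2c1O[C@H](c1ccc(O)cc1O)CC2=O | target

**Step count and risks**

Total steps: 16. Longest linear sequence: 13 (steps 1–6, 9–12, 14–16).

Steps most likely to fail:

1. Step 9. The donor-substituted cyclobutenone may open only at temperatures at which the siloxyalkyne isomerises to a silylketene and the vinylketene dimerises. Fallback from 25 and 16 back to 30: the vinylketene is made at room temperature by elimination instead of electrocyclic opening. LiOH in aqueous THF cleaves the strained ring of 25 (retro-Claisen type) to (2E)-3-tert-butoxy-7-methylocta-2,6-dienoic acid F1, and (COCl)2 converts it into the acid chloride F2. Slow addition of F2 to Et3N and 16 generates vinylketene 26 by 1,4-dehydrochlorination. Its [2+2] adduct 27 is then taken through 28 and 29 to 30 by gentle warming (60–80 °C), which the siloxyalkyne should tolerate.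

2. Step 15. Facial discrimination in the ring closure may be poor, and the C2 configuration may erode through reversible ring opening under the basic catalyst. Fallback from 39 back to 40: NaOAc in refluxing EtOH closes ring C without stereocontrol to the C2-epimeric flavanone F3. Noyori asymmetric transfer hydrogenation with RuCl(p-cymene)[(R,R)-TsDPEN] and HCO2H–Et3N then reduces only the 2R epimer, to the cis (2R,4R)-flavan-4-ol F4, and the untouched 2S ketone 40 is separated by chromatography (kinetic resolution of flavanones by transfer hydrogenation).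

3. Step 12. The silyl group may migrate from oxygen to the lithiated carbon, and the hindered aryllithium may deprotonate the acetamide instead of adding to it. Fallback from 32 back to 35: Stille coupling of 32 with tributyl(1-ethoxyvinyl)stannane (Pd[P(t-Bu)3]2, dioxane, 90 °C) gives the aryl enol ether F5 without any carbanion, and brief treatment with dilute aqueous HCl in THF at 0 °C hydrolyses it to ketone 35.

**Further compounds**

F1 | step 9 | (2E)-3-tert-butoxy-7-methylocta-2,6-dienoic acid | CC(C)=CCC/C(OC(C)(C)C)=C\C(=O)O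
F2 | step 9 | (2E)-3-tert-butoxy-7-methylocta-2,6-dienoyl chloride | CC(C)=CCC/C(OC(C)(C)C)=C\C(Cl)=O
F3 | step 15 | 2-[2,4-bis(methoxymethoxy)phenyl]-5-tert-butoxy-7-(methoxymethoxy)-8-[(2R)-5-methyl-2-(prop-1-en-2-yl)hex-4-en-1-yl]-6-(3-methylbut-2-en-1-yl)-2,3-dihydro-4H-chromen-4-one (both C2 epimers) | C=C(C)[C@H](CC=C(C)C)Cc1c(OCOC)c(CC=C(C)C)c(OC(C)(C)C)c2c1OC(c1ccc(OCOC)cc1OCOC)CC2=O
F4 | step 15 | (2R,4R)-2-[2,4-bis(methoxymethoxy)phenyl]-5-tert-butoxy-7-(methoxymethoxy)-8-[(2R)-5-methyl-2-(prop-1-en-2-yl)hex-4-en-1-yl]-6-(3-methylbut-2-en-1-yl)-3,4-dihydro-2H-chromen-4-ol | C=C(C)[C@H](CC=C(C)C)Cc1c(OCOC)c(CC=C(C)C)c(OC(C)(C)C)c2c1O[C@@H](c1ccc(OCOC)cc1OCOC)C[C@H]2O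
F5 | step 12 | {3-tert-butoxy-2-(1-ethoxyethenyl)-5-(methoxymethoxy)-6-[(2R)-5-methyl-2-(prop-1-en-2-yl)hex-4-en-1-yl]-4-(3-methylbut-2-en-1-yl)phenoxy}triisopropylsilane | C=C(C)[C@H](CC=C(C)C)Cc1c(OCOC)c(CC=C(C)C)c(OC(C)(C)C)c(C(=C)OCC)c1O[Si](C(C)C)(C(C)C)C(C)C
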